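The route rests on opening the oxolane (O1, C2 bearing the aryl group, C3 bearing the CH2O arm, C4, C5H2) at the ring bond C3–C4 and cutting the C4 methylene arm from its guaiacyl ring. One nickel-catalysed reductive cascade should make both bonds: a C3 radical from a secondary bromide closes 5-exo onto an O-allyl group, the exocyclic radical is arylated, and C3 and C4 are set relative to C2. The precursor is the allyl ether of an enantiopure 1-aryl-2-bromo-3-silyloxypropan-1-ol, its benzylic centre fixed by an auxiliary-controlled bromoacetate aldol, together with benzyl-protected 4-bromoguaiacol. Desilylation, acylation with (R)-2-methylbutanoic acid and debenzylation then give the target.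

Key step: step 7

Remark: the configuration at the bromine-bearing carbon is erased when the radical forms, so the precursor is carried as the single (2S) epimer that the aldol supplies; this has no bearing on the outcome.

Step 1
Reactants: 1 4-bromo-2-methoxyphenol
Product: 2 1-(benzyloxy)-4-bromo-2-methoxybenzene
Conditions: BnBr (1.1 equiv), K2CO3, DMF, rt
Reagents that add atoms: benzyl bromide, BrCc1ccccc1
Why: Williamson ether synthesis: K2CO3 generates the phenoxide, which displaces bromide from benzyl bromide by SN2, and the aryl bromide is inert under these conditions.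

Step 2
Reactants: 3 (4R)-4-benzyl-1,3-oxazolidin-2-one; 4 bromoacetyl bromide
Product: 6 (4R)-4-benzyl-3-(bromoacetyl)-1,3-oxazolidin-2-one, via N-lithio oxazolidinone 5 (not isolated)
Conditions: n-BuLi, THF, −78 °C; then 4, −78 → 0 °C
Reagents that add atoms: none
Why: N-acylation of a lithiated oxazolidinone (nucleophilic acyl substitution): at −78 °C the amide anion attacks the acyl bromide carbon, which is far more electrophilic than the CH2Br carbon, and the stereocentre of the auxiliary is not involved.

Step 3
Reactants: 6 (4R)-4-benzyl-3-(bromoacetyl)-1,3-oxazolidin-2-one; 7 4-(benzyloxy)-3-methoxybenzaldehyde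
Product: 10 (4R)-4-benzyl-3-[(2R,3S)-3-[4-(benzyloxy)-3-methoxyphenyl]-2-bromo-3-hydroxypropanoyl]-1,3-oxazolidin-2-one, via dibutylboron enolate 8 (not isolated), via dibutylboron aldolate 9 (not isolated)
Conditions: Bu2BOTf, i-Pr2NEt, CH2Cl2, −78 → 0 °C; then 7, −78 → 0 °C; pH 7 buffer, MeOH, 30% H2O2, 0 °C
Reagents that add atoms: none
Why: Evans syn-aldol reaction: soft enolisation gives the (Z)-boron enolate, which adds to the aldehyde through a closed six-membered chair transition state on the enolate face turned away from the benzyl group of the auxiliary, so that the carbinol carbon should be set as (3S) and the bromine-bearing carbon as (2R); since the minor isomers are diastereomers they can be removed by chromatography or crystallisation and the benzylic centre enters the route configurationally pure.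

Step 4
Reactants: 10 (4R)-4-benzyl-3-[(2R,3S)-3-[4-(benzyloxy)-3-methoxyphenyl]-2-bromo-3-hydroxypropanoyl]-1,3-oxazolidin-2-one
Product: 11 (1S,2S)-1-[4-(benzyloxy)-3-methoxyphenyl]-2-bromopropane-1,3-diol
Conditions: LiBH4, MeOH (1 equiv), THF, −10 → 0 °C; pH 7 buffer quench
Reagents that add atoms: none
Why: Reductive cleavage of an N-acyloxazolidinone: borohydride adds to the activated exocyclic imide carbonyl, the auxiliary is expelled and the aldehyde so freed is reduced on to the primary alcohol, while the low temperature and buffered quench should keep the alkoxyborates from displacing the neighbouring bromide; no stereocentre is touched (the descriptor of the bromine-bearing carbon changes from R to S only because the substituent priorities change).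

Step 5
Reactants: 11 (1S,2S)-1-[4-(benzyloxy)-3-methoxyphenyl]-2-bromopropane-1,3-diol
Product: 12 (1S,2S)-1-[4-(benzyloxy)-3-methoxyphenyl]-2-bromo-3-[(tert-butyldiphenylsilyl)oxy]propan-1-ol
Conditions: TBDPSCl (1.05 equiv), imidazole, CH2Cl2, 0 °C
Reagents that add atoms: tert-butyl(chloro)diphenylsilane, CC(C)(C)[Si](Cl)(c1ccccc1)c1ccccc1
Why: Silyl ether formation: the bulky chlorosilane reacts with the primary hydroxyl much faster than with the hindered secondary benzylic one, and imidazole is too weak a base to close the bromohydrin to an epoxide.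

Step 6
Reactants: 12 (1S,2S)-1-[4-(benzyloxy)-3-methoxyphenyl]-2-bromo-3-[(tert-butyldiphenylsilyl)oxy]propan-1-ol; 13 allyl 2,2,2-trichloroacetimidate
Product: 14 {[(2S,3S)-3-[4-(benzyloxy)-3-methoxyphenyl]-2-bromo-3-(prop-2-en-1-yloxy)propyl]oxy}(tert-butyl)diphenylsilane (the allyl ether of 12)
Conditions: 13 (2 equiv), TfOH (5 mol %), cyclohexane/CH2Cl2 2:1, 0 °C → rt
Reagents that add atoms: none
Why: Acid-catalysed trichloroacetimidate etherification: the protonated imidate hands its allyl group to the neutral hydroxyl, so no alkoxide that could displace the neighbouring bromide is ever formed, and the electron-withdrawing bromine next to the carbinol carbon together with the non-polar medium should hold back ionisation of the benzylic C–O bond, which therefore keeps its configuration.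

Step 7
Reactants: 14 {[(2S,3S)-3-[4-(benzyloxy)-3-methoxyphenyl]-2-bromo-3-(prop-2-en-1-yloxy)propyl]oxy}(tert-butyl)diphenylsilane; 2 1-(benzyloxy)-4-bromo-2-methoxybenzene
Product: 15 {[(2R,3S,4S)-2-[4-(benzyloxy)-3-methoxyphenyl]-4-{[4-(benzyloxy)-3-methoxyphenyl]methyl}oxolan-3-yl]methoxy}(tert-butyl)diphenylsilane (2,3-trans, 3,4-cis)
Conditions: 2 (1.5 equiv), NiBr2·glyme (10 mol %), 4,4'-di-tert-butyl-2,2'-bipyridine (10 mol %), Zn dust (2.5 equiv), NaI (25 mol %), DMA, 25–40 °C
Reagents that add atoms: none
Why: Nickel-catalysed reductive cyclisation–arylation (a cross-electrophile coupling with a radical ring closure in between): Zn reduces NiBr2 to a zerovalent nickel bipyridine complex that adds oxidatively to aryl bromide 2, while a monovalent nickel species abstracts the bromine atom of 14, so that the bromine-bearing carbon becomes a planar radical (the future C3) and its configuration is of no consequence. This radical closes 5-exo-trig onto the O-allyl double bond, forming C3–C4 and with it the oxolane ring (O1, C2, C3, C4, C5), and the exocyclic primary radical is captured by the arylnickel bromide, reductive elimination from trivalent nickel then making the CH2–aryl bond. The closest known reaction type is the nickel/Zn tandem cyclisation–coupling of β-bromoalkyl allyl ethers, bromoacetals included, with aryl halides. C3 is controlled by the existing C2 centre: in the chair-like transition state of the 3-oxahex-5-enyl radical the C2 aryl group lies pseudoequatorial and the CH2OSi group on the radical carbon turns away from it, which should give 2,3-trans. C4 is fixed in the same transition state, in which a substituent on the radical carbon and the forming exocyclic CH2 end up cis, which should give 3,4-cis, any 3,4-trans isomer being the expected minor product and separable by chromatography. The step needs ring closure to outrun bimolecular capture of the C3 radical and cross-coupling to outrun biaryl and bialkyl formation; the first is secured by the high rate of the 5-exo closure against the low concentration of arylnickel, the second by the different ways the two bromides are activated (oxidative addition for the aryl, halogen-atom abstraction for the alkyl) and by a moderate excess of 2.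

Step 8
Reactants: 15 {[(2R,3S,4S)-2-[4-(benzyloxy)-3-methoxyphenyl]-4-{[4-(benzyloxy)-3-methoxyphenyl]methyl}oxolan-3-yl]methoxy}(tert-butyl)diphenylsilane
Product: 16 [(2R,3S,4S)-2-[4-(benzyloxy)-3-methoxyphenyl]-4-{[4-(benzyloxy)-3-methoxyphenyl]methyl}oxolan-3-yl]methanol
Conditions: Bu4NF, THF, 0 °C → rt
Reagents that add atoms: none
Why: Fluoride-mediated desilylation driven by the strong Si–F bond; benzyl ethers, the oxolane and the three stereocentres are inert to Bu4NF.

Step 9
Reactants: 16 [(2R,3S,4S)-2-[4-(benzyloxy)-3-methoxyphenyl]-4-{[4-(benzyloxy)-3-methoxyphenyl]methyl}oxolan-3-yl]methanol; 17 (R)-2-methylbutanoic acid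
Product: 19 [(2R,3S,4S)-2-[4-(benzyloxy)-3-methoxyphenyl]-4-{[4-(benzyloxy)-3-methoxyphenyl]methyl}oxolan-3-yl]methyl (2R)-2-methylbutanoate, via O-acylisourea 18 (not isolated)
Conditions: DCC, DMAP (10 mol %), CH2Cl2, 0 °C → rt
Reagents that add atoms: none
Why: Steglich esterification: the O-acylisourea is passed on by DMAP as an acylpyridinium ion to the unhindered primary alcohol, and an α-branched alkanoic acid without further activating groups should keep its (R) configuration under these mild conditions.

Step 10
Reactants: 19 [(2R,3S,4S)-2-[4-(benzyloxy)-3-methoxyphenyl]-4-{[4-(benzyloxy)-3-methoxyphenyl]methyl}oxolan-3-yl]methyl (2R)-2-methylbutanoate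
Product: 20 [(2R,3S,4S)-2-(4-hydroxy-3-methoxyphenyl)-4-[(4-hydroxy-3-methoxyphenyl)methyl]oxolan-3-yl]methyl (2R)-2-methylbutanoate
Conditions: H2 (1 atm), 10% Pd/C, EtOAc, rt
Reagents that add atoms: none
Why: Catalytic hydrogenolysis of the two aryl benzyl ethers, which in a neutral aprotic solvent at atmospheric pressure should be far faster than cleavage of the cyclic benzylic C2–O1 bond, so the reaction is stopped once two equivalents of hydrogen are taken up; the ester and all four stereocentres are unaffected.

Compound list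
1 | 4-bromo-2-methoxyphenol | Oc1ccc(Br)cc1OC | starting material
2 | 1-(benzyloxy)-4-bromo-2-methoxybenzene | Brc1ccc(OCc2ccccc2)c(OC)c1 | intermediate
3 | (4R)-4-benzyl-1,3-oxazolidin-2-one | O=C1N[C@H](Cc2ccccc2)CO1 | starting material
4 | bromoacetyl bromide | BrCC(Br)=O | starting material
5 | lithium (4R)-4-benzyl-2-oxo-1,3-oxazolidin-3-ide (N-lithio derivative of 3) | [Li]N1[C@H](Cc2ccccc2)COC1=O | intermediate
6 | (4R)-4-benzyl-3-(bromoacetyl)-1,3-oxazolidin-2-one | O=C(CBr)N1[C@H](Cc2ccccc2)COC1=O | intermediate
7 | 4-(benzyloxy)-3-methoxybenzaldehyde | O=Cc1ccc(OCc2ccccc2)c(OC)c1 | starting material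
8 | (4R)-4-benzyl-3-[(Z)-2-bromo-1-(dibutylboranyloxy)ethenyl]-1,3-oxazolidin-2-one (boron enolate of 6) | CCCCB(CCCC)O/C(=C\Br)N1[C@H](Cc2ccccc2)COC1=O | intermediate
9 | O-dibutylboranyl derivative of 10 (boron aldolate) | CCCCB(CCCC)O[C@H]([C@@H](Br)C(=O)N1[C@H](Cc2ccccc2)COC1=O)c1ccc(OCc2ccccc2)c(OC)c1 | intermediate
10 | (4R)-4-benzyl-3-[(2R,3S)-3-[4-(benzyloxy)-3-methoxyphenyl]-2-bromo-3-hydroxypropanoyl]-1,3-oxazolidin-2-one | O=C([C@H](Br)[C@@H](O)c1ccc(OCc2ccccc2)c(OC)c1)N1[C@H](Cc2ccccc2)COC1=O | intermediate
11 | (1S,2S)-1-[4-(benzyloxy)-3-methoxyphenyl]-2-bromopropane-1,3-diol | OC[C@H](Br)[C@@H](O)c1ccc(OCc2ccccc2)c(OC)c1 | intermediate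
12 | (1S,2S)-1-[4-(benzyloxy)-3-methoxyphenyl]-2-bromo-3-[(tert-butyldiphenylsilyl)oxy]propan-1-ol | CC(C)(C)[Si](c1ccccc1)(c1ccccc1)OC[C@H](Br)[C@@H](O)c1ccc(OCc2ccccc2)c(OC)c1 | intermediate
13 | allyl 2,2,2-trichloroacetimidate | C=CCOC(=N)C(Cl)(Cl)Cl | starting material
14 | {[(2S,3S)-3-[4-(benzyloxy)-3-methoxyphenyl]-2-bromo-3-(prop-2-en-1-yloxy)propyl]oxy}(tert-butyl)diphenylsilane | C=CCO[C@H]([C@@H](Br)CO[Si](c1ccccc1)(c1ccccc1)C(C)(C)C)c1ccc(OCc2ccccc2)c(OC)c1 | intermediate
15 | {[(2R,3S,4S)-2-[4-(benzyloxy)-3-methoxyphenyl]-4-{[4-(benzyloxy)-3-methoxyphenyl]methyl}oxolan-3-yl]methoxy}(tert-butyl)diphenylsilane | CC(C)(C)[Si](c1ccccc1)(c1ccccc1)OC[C@@H]1[C@H](Cc2ccc(OCc3ccccc3)c(OC)c2)CO[C@H]1c1ccc(OCc2ccccc2)c(OC)c1 | intermediate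
16 | [(2R,3S,4S)-2-[4-(benzyloxy)-3-methoxyphenyl]-4-{[4-(benzyloxy)-3-methoxyphenyl]methyl}oxolan-3-yl]methanol | OC[C@@H]1[C@H](Cc2ccc(OCc3ccccc3)c(OC)c2)CO[C@H]1c1ccc(OCc2ccccc2)c(OC)c1 | intermediate
17 | (R)-2-methylbutanoic acid | CC[C@@H](C)C(=O)O | starting material
18 | N,N'-dicyclohexyl-O-[(2R)-2-methylbutanoyl]isourea | CC[C@@H](C)C(=O)OC(=NC1CCCCC1)NC1CCCCC1 | intermediate
19 | [(2R,3S,4S)-2-[4-(benzyloxy)-3-methoxyphenyl]-4-{[4-(benzyloxy)-3-methoxyphenyl]methyl}oxolan-3-yl]methyl (2R)-2-methylbutanoate | CC[C@@H](C)C(=O)OC[C@@H]1[C@H](Cc2ccc(OCc3ccccc3)c(OC)c2)CO[C@H]1c1ccc(OCc2ccccc2)c(OC)c1 | intermediate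
20 | [(2R,3S,4S)-2-(4-hydroxy-3-methoxyphenyl)-4-[(4-hydroxy-3-methoxyphenyl)methyl]oxolan-3-yl]methyl (2R)-2-methylbutanoate | CC[C@@H](C)C(=O)OC[C@@H]1[C@H](Cc2ccc(O)c(OC)c2)CO[C@H]1c1ccc(O)c(OC)c1 | target

Total step count: 10.
Longest linear sequence: 9 steps (steps 2 to 10); step 1 is a one-step branch that joins at step 7.

Steps most likely to fail

Step 7. The radical and organonickel intermediates may take other paths: closure with incomplete control at C4 (3,4-trans ring formation), hydrodebromination or zinc-induced β-elimination of the bromoether before closure, and homocoupling of 2. The fallback separates ring closure from arylation and sets out from 12. Etherification with prop-2-ynyl 2,2,2-trichloroacetimidate (TfOH cat., cyclohexane/CH2Cl2) would give the propargyl ether F1. Slow addition of Bu3SnH with AIBN (benzene, 80 °C) would effect a 5-exo-dig radical closure to the 2,3-trans 4-methylideneoxolane F2. Hydroboration with 9-BBN (THF, rt) from the ring face opposite the C3 arm would give the 3,4-cis B-alkyl borane F3, which is not isolated. A B-alkyl Suzuki–Miyaura coupling with 2 (PdCl2(dppf), aqueous K3PO4, THF/DMF, 60 °C) would then return to the route at 15.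

Step 6. The acid may ionise the electron-rich benzylic carbinol, with loss of configuration or elimination, or the imidate may rearrange before it transfers its allyl group. The fallback avoids acid altogether and sets out from 12. Treatment with Et2Zn (0.5 equiv, THF, 0 °C) would give the zinc bis-alkoxide F4, a weakly basic alkoxide that should not readily displace the neighbouring bromide and is not isolated. Palladium-catalysed allylic etherification with allyl acetate (Pd(OAc)2, 2-(di-tert-butylphosphino)biphenyl, THF, rt) would then return to the route at 14.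

Step 4. Under the basic hydride conditions an alkoxide may displace the neighbouring bromide (epoxide closure) or the aldolate may fragment by retro-aldol cleavage. The fallback changes the order of events and sets out from 10. The benzylic hydroxyl would first be allylated with 13 (TfOH cat.) to give the allyl ether imide F5, which can neither fragment nor close through the benzylic oxygen and whose acyl group further disfavours benzylic ionisation. LiBH4 reduction of F5 would give the primary bromo alcohol F6, and silylation with TBDPSCl/imidazole would return to the route at 14.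

Further compounds
F1 | step 7 | tert-butyl{[(2S,3S)-3-[4-(benzyloxy)-3-methoxyphenyl]-2-bromo-3-(prop-2-yn-1-yloxy)propyl]oxy}diphenylsilane | C#CCO[C@H]([C@@H](Br)CO[Si](c1ccccc1)(c1ccccc1)C(C)(C)C)c1ccc(OCc2ccccc2)c(OC)c1
F2 | step 7 | {[(2R,3S)-2-[4-(benzyloxy)-3-methoxyphenyl]-4-methylideneoxolan-3-yl]methoxy}(tert-butyl)diphenylsilane | CC(C)(C)[Si](c1ccccc1)(c1ccccc1)OC[C@@H]1C(=C)CO[C@H]1c1ccc(OCc2ccccc2)c(OC)c1
F3 | step 7 | 9-{[(2R,3S,4S)-oxolan-4-yl]methyl}-9-borabicyclo[3.3.1]nonane adduct of F2 (boron on the exocyclic CH2, 3,4-cis) | CC(C)(C)[Si](c1ccccc1)(c1ccccc1)OC[C@@H]1[C@H](CB2C3CCCC2CCC3)CO[C@H]1c1ccc(OCc2ccccc2)c(OC)c1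
F4 | step 6 | zinc bis-alkoxide of 12 | [Zn](O[C@H]([C@@H](Br)CO[Si](c1ccccc1)(c1ccccc1)C(C)(C)C)c1ccc(OCc2ccccc2)c(OC)c1)O[C@H]([C@@H](Br)CO[Si](c1ccccc1)(c1ccccc1)C(C)(C)C)c1ccc(OCc2ccccc2)c(OC)c1
F5 | step 4 | (4R)-4-benzyl-3-[(2R,3S)-3-[4-(benzyloxy)-3-methoxyphenyl]-2-bromo-3-(prop-2-en-1-yloxy)propanoyl]-1,3-oxazolidin-2-one | C=CCO[C@H]([C@@H](Br)C(=O)N1[C@H](Cc2ccccc2)COC1=O)c1ccc(OCc2ccccc2)c(OC)c1
F6 | step 4 | (2S,3S)-3-[4-(benzyloxy)-3-methoxyphenyl]-2-bromo-3-(prop-2-en-1-yloxy)propan-1-ol | C=CCO[C@H]([C@@H](Br)CO)c1ccc(OCc2ccccc2)c(OC)c1
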